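The plan rests on one structural fact: each isoprenoid group is bonded to an aromatic carbon directly adjacent to an oxygenated one, C8 of ring A (flanked by O7) for the prenyl chain and C3' of ring B (flanked by O4') for the pyran. Both are therefore disconnected to C5 ethers on the two phenols of (S)-liquiritigenin, whose C2 centre is purchased and never touched. The precursor is the 7-O-(2-methylbut-3-en-2-yl), 4'-O-(2-methylbut-3-yn-2-yl) bis-ether. A single thermolysis in a neutral medium moves the allyl unit to C8 by aromatic Claisen rearrangement and converts the propargyl ether into the fused 2,2-dimethylpyran, so three bonds and one ring form and the free target emerges.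

Key step: step 4

Remark: (S)-liquiritigenin is assumed to be purchased as the single enantiomer; the C2 descriptor stays (S) throughout because the CIP order O1 > C1' > C3 > H never changes; optical purity is to be checked by chiral HPLC after steps 1, 3 and 4, and the acid-labile tertiary ethers are purified on neutral alumina.

Step 1
Reactants: 1 (S)-liquiritigenin [(2S)-7-hydroxy-2-(4-hydroxyphenyl)chroman-4-one]; 2 3-chloro-3-methylbut-1-yne
Product: 3 (2S)-2-(4-hydroxyphenyl)-7-[(2-methylbut-3-yn-2-yl)oxy]chroman-4-one
Conditions: 2 (1.1 equiv), DBU (1.1 equiv), CuCl2·2H2O (1 mol %), MeCN, −10 to 0 °C; pH 7 buffer quench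
Reagents that add atoms: 3-chloro-3-methylbut-1-yne (2), CC(C)(Cl)C#C
Why: Copper-catalysed propargylic etherification of a phenol with a tertiary propargylic chloride (through a copper acetylide/allenylidene) is well established, and with one equivalent of amidine base only the markedly more acidic 7-OH, a vinylogous acid para to the C4 carbonyl, should be ionised and alkylated, while the cold, short exposure should keep C3–H enolisation and opening of ring C too slow to matter; no stereocentre is formed.

Step 2
Reactants: 3 (2S)-2-(4-hydroxyphenyl)-7-[(2-methylbut-3-yn-2-yl)oxy]chroman-4-one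
Product: 4 (2S)-2-(4-hydroxyphenyl)-7-[(2-methylbut-3-en-2-yl)oxy]chroman-4-one
Conditions: H2 (1 atm), Lindlar catalyst, quinoline, EtOAc, rt, stopped at 1 equiv uptake
Reagents that add atoms: none
Why: Lindlar semi-hydrogenation of a terminal alkyne stops at the alkene on the lead- and quinoline-poisoned catalyst and should leave the aryl ketone, the benzylic C2–O1 bond and the phenol untouched, and the tertiary allyl aryl ether is thermally stable at room temperature, so no premature Claisen shift is expected.

Step 3
Reactants: 4 (2S)-2-(4-hydroxyphenyl)-7-[(2-methylbut-3-en-2-yl)oxy]chroman-4-one; 2 3-chloro-3-methylbut-1-yne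
Product: 5 (2S)-7-[(2-methylbut-3-en-2-yl)oxy]-2-{4-[(2-methylbut-3-yn-2-yl)oxy]phenyl}chroman-4-one
Conditions: 2 (1.5 equiv), DBU (1.3 equiv), CuCl2·2H2O (1 mol %), MeCN, −10 to 0 °C; pH 7 buffer quench
Reagents that add atoms: 3-chloro-3-methylbut-1-yne (2), CC(C)(Cl)C#C
Why: The same copper-catalysed propargylic etherification now meets the only remaining acidic site, the ordinary 4'-phenol, which is the standard substrate class for this reaction, and the allyl ether, the ketone and C2 should remain spectators as long as the mixture is kept at or below 0 °C and quenched at neutral pH.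

Step 4
Reactants: 5 (2S)-7-[(2-methylbut-3-en-2-yl)oxy]-2-{4-[(2-methylbut-3-yn-2-yl)oxy]phenyl}chroman-4-one
Product: 9 (2S)-2-(2,2-dimethyl-2H-chromen-6-yl)-7-hydroxy-8-(3-methylbut-2-en-1-yl)chroman-4-one (the target), via 8-prenyl phenol 6 (not isolated), via ortho-allenylphenol 7 (not isolated), via ortho-quinone methide 8 (not isolated)
Conditions: degassed o-xylene (0.02 M), Ar, 110 °C then 140 °C, one pot; neutral alumina
Reagents that add atoms: none
Why: On ring A the tertiary allyl aryl ether passes through a chair [3,3] transition state with inversion of the allyl unit and, after re-aromatising tautomerisation, gives phenol 6 with the new C8–CH2 bond. On ring B the aryl propargyl ether undergoes a propargyl Claisen [3,3] shift and enolisation to allenylphenol 7 (C3'–C bond), a 1,5-hydrogen shift from O–H to the central allene carbon gives the (Z)-ortho-quinone methide 8, and 8 closes the pyran by a thermal disrotatory oxa-6π electrocyclisation that forms the O4'–CMe2 bond. Both halves are known reaction types, the rearrangement of aryl 1,1-dimethylallyl ethers to ortho-prenylphenols and of aryl 1,1-dimethylpropargyl ethers to 2,2-dimethyl-2H-chromenes, here simply run in the same flask. No stereocentre is created (the CMe2 carbon is not stereogenic) and no bond to C2 is broken, so the (S) configuration is carried through, and an aprotic medium free of acid and base should keep ring C from opening to the chalcone and re-closing. The selectivity required is C8 over C6 on ring A, which the substrate should secure through the higher π-bond order of C7–C8 in 7-oxygenated chroman-4-ones, the carbon flanked by O1 and O7 being the usual terminus; ring B raises no question because C3' and C5' are equivalent. Holding first at the lower temperature lets the faster allyl shift finish before the propargyl cascade begins, and high dilution protects 8 from intermolecular trapping.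

Compound list
1 | (S)-liquiritigenin, (2S)-7-hydroxy-2-(4-hydroxyphenyl)chroman-4-one | Oc1ccc2c(c1)O[C@H](c1ccc(O)cc1)CC2=O | starting material
2 | 3-chloro-3-methylbut-1-yne | CC(C)(Cl)C#C | starting material
3 | (2S)-2-(4-hydroxyphenyl)-7-[(2-methylbut-3-yn-2-yl)oxy]chroman-4-one | C#CC(C)(C)Oc1ccc2c(c1)O[C@H](c1ccc(O)cc1)CC2=O | intermediate
4 | (2S)-2-(4-hydroxyphenyl)-7-[(2-methylbut-3-en-2-yl)oxy]chroman-4-one | C=CC(C)(C)Oc1ccc2c(c1)O[C@H](c1ccc(O)cc1)CC2=O | intermediate
5 | (2S)-7-[(2-methylbut-3-en-2-yl)oxy]-2-{4-[(2-methylbut-3-yn-2-yl)oxy]phenyl}chroman-4-one | C=CC(C)(C)Oc1ccc2c(c1)O[C@H](c1ccc(OC(C)(C)C#C)cc1)CC2=O | intermediate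
6 | (2S)-7-hydroxy-8-(3-methylbut-2-en-1-yl)-2-{4-[(2-methylbut-3-yn-2-yl)oxy]phenyl}chroman-4-one | CC(C)=CCc1c(O)ccc2c1O[C@H](c1ccc(OC(C)(C)C#C)cc1)CC2=O | intermediate
7 | (2S)-7-hydroxy-2-[4-hydroxy-3-(3-methylbuta-1,2-dien-1-yl)phenyl]-8-(3-methylbut-2-en-1-yl)chroman-4-one | CC(C)=CCc1c(O)ccc2c1O[C@H](c1ccc(O)c(C=C=C(C)C)c1)CC2=O | intermediate
8 | (2S)-7-hydroxy-8-(3-methylbut-2-en-1-yl)-2-[(3Z)-3-(3-methylbut-2-en-1-ylidene)-4-oxocyclohexa-1,5-dien-1-yl]chroman-4-one | CC(C)=CCc1c(O)ccc2c1O[C@H](C1=C/C(=C/C=C(C)C)C(=O)C=C1)CC2=O | intermediate
9 | (2S)-2-(2,2-dimethyl-2H-chromen-6-yl)-7-hydroxy-8-(3-methylbut-2-en-1-yl)chroman-4-one | CC(C)=CCc1c(O)ccc2c1O[C@H](c1ccc3c(c1)C=CC(C)(C)O3)CC2=O | target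

Total step count: 4. Longest linear sequence: 4 steps (1 → 3 → 4 → 5 → 9).

Steps most likely to fail

Step 4. Several processes may interfere:
- attack of the allyl unit at C6 instead of C8;
- heterolytic loss of the tertiary allyl group before it can shift;
- slow thermal opening and re-closure of ring C that lowers the optical purity;
- acid-promoted addition of the freshly formed 7-OH to the prenyl double bond at the temperature that ring B requires.

The fallback divides the operation and replaces heat by catalysis. It sets out from 5: a Eu(fod)3-catalysed aromatic Claisen rearrangement (CHCl3, 50–60 °C) should give phenol 6, which is now isolated. A gold(I)-catalysed 6-endo-dig intramolecular hydroarylation of the aryl propargyl ether (Ph3PAuNTf2, CH2Cl2, rt) should then close the 2,2-dimethyl-2H-chromene, and the route is rejoined at 9. At room temperature activation of the terminal alkyne should be much faster than any addition of the phenol to the trisubstituted alkene. This fallback makes no compound outside the list (F0).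

Step 3. Stoichiometric ionisation of the 4'-phenol may promote reversible opening of ring C (retro-oxa-Michael through the chalcone or a quinone methide), so that optical purity is partly lost during the alkylation. The fallback restores it by kinetic resolution and sets out from 5 of lowered optical purity. Asymmetric transfer hydrogenation with RuCl[(R,R)-TsDPEN](p-cymene) in HCO2H/Et3N (5:2) and EtOAc at room temperature should reduce the unwanted (2R)-ketone, the matched substrate, to the 2,4-cis alcohol (2R,4R)-7-[(2-methylbut-3-en-2-yl)oxy]-2-{4-[(2-methylbut-3-yn-2-yl)oxy]phenyl}chroman-4-ol F1. F1 is removed by chromatography, while the slower-reacting (S)-ketone is recovered and re-enters the route at 5. The sense of induction is taken from that of aryl alkyl ketones: the (R,R) catalyst gives the (R)-carbinol, with hydride delivered anti to the 2-aryl group. The slightly acidic medium should prevent racemisation during the resolution.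

Step 1. Discrimination between the two phenols may be incomplete, leading to alkylation at O4' or at both oxygens, and ring C may begin to open under the amidine base. The fallback avoids the amine base and the hydrogenation altogether and sets out from 1. A palladium(0)-catalysed decarboxylative Tsuji–Trost O-allylation with tert-butyl (2-methylbut-3-en-2-yl) carbonate F2 (made from 2-methylbut-3-en-2-ol and Boc2O; Pd(PPh3)4, THF, 0 °C) should deliver the branched 1,1-dimethylallyl ether at the most acidic phenol. The alkoxide base is generated only once per turnover and is consumed by the 7-OH, and attack at the more substituted allyl terminus is the kinetic outcome at low temperature. The route is rejoined at 4, so 3 and step 2 are no longer needed.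

Further compounds
F0 | step 4 | none | none
F1 | step 3 | (2R,4R)-7-[(2-methylbut-3-en-2-yl)oxy]-2-{4-[(2-methylbut-3-yn-2-yl)oxy]phenyl}chroman-4-ol | C=CC(C)(C)Oc1ccc2c(c1)O[C@@H](c1ccc(OC(C)(C)C#C)cc1)C[C@H]2O
F2 | step 1 | tert-butyl (2-methylbut-3-en-2-yl) carbonate | C=CC(C)(C)OC(=O)OC(C)(C)C
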